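Counted in percent of the G charged, X and E stand on one scale, and on that scale I reckoned what the flask, whose run so far is elm, still held.

all flasks: G 0.30 M
- elm: X 0.90 equiv; the very flask that is asked about, followed so far
- alder: X 1.4 equiv; run made earlier
- flask: X 0.900 equiv; time 50 min

| run | time / min | E / % |
|---|---|---|
| elm | 4.00 | 77 |
| elm | 10.0 | 84 |
| elm | 20.0 | 82 |
| elm | 50.0 | 83 |
| alder | 6.00 | 99 |
| alder | 20.0 | 99 |
| alder | 30.0 | 100 |
| alder | 50.0 | 100 |

(standard deviation of a reading: 1.5 percentage points)

- autumn: at 50 min take out 90% of the E then present, then wait 1.5 h
- midnight: at 50 min add X, 100% of the amount charged, then wait 1.5 h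
- spring: at 50 min add G, 50.0% of the amount charged, then wait 1.5 h
- summer: change nothing and wait 1.5 h more

- what is taken out of E is counted as made
- steps thought possible: G + X -> E; G + X -> Z; X <-> L
- additions bring no volume worth counting

- E, in percent of the G first charged, at 50 min
- the option that brings most further E ("none" if no option brings more than 2 percentage points) (autumn / midnight / spring / summer / none)
- E present, with what was taken out counted in, in percent of the G first charged, after midnight
- E present, with what was taken out counted in, in percent of the G first charged, after summer

The elm readings from 10.0 min on average 83.0%, good to 0.87 percentage points, and I took that plateau as E now, while the X charge stands at 90.0%. The shortfall came to 7 points: the X charge minus the plateau, which is X that did not reach E. Alder, with 1.4 equiv of X, reached 100%, so I took X as the limiting reagent in elm. With the readings flat, I expected summer, autumn and spring to add nothing and midnight to add E.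

The shortfall also brackets midnight, working with what is left. Had it taken G along, the G left would be the part the X charge never matched, 10 points. Had it taken X without G, the G left would be 17 points. So I expected between 93.0% and 100% after midnight.

The forecast gave 83% now, midnight as best, 99.5% after midnight and 83.5% after summer, on the ground that “E forms irreversibly and simply runs out of X”.

The flask gave 83.2% now, midnight as best with 11 points gained, 94.5% after midnight, which lies inside the range I expected , and 83.2% after summer.

    G + X → E (k = 4.30 L mol⁻¹ min⁻¹)
    G + X → Z, rate k2*[G] as long as [X] is above zero (k = 0.0150 min⁻¹)
    X ⇌ L (K = 2.30, k = 0.0140 min⁻¹)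

At 0.651 min in the flask, the half-life of G by the step into E was 1.1 min, shorter than the 46 min by the step into Z. At 50.0 min the flask held X at 0%, and its own shortfall, the X charge minus its E, came to 6.8 points, which stood as Z at 5.31% and L at 0.00462 M, or 1.54% of the G charge. In the neighbour with 0.360 equiv of X, the shortfall was 4.4 points, held as Z at 4.08% and L at 0.310% of the G charge.

(The earlier runs and the new flask are simulated on assumed constants; scatter was added.)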